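**Retrosynthetic overview**

1. The C3 ester is cut to give the enol-silylated diosphenol alcohol and a silyl-protected (2E,4E,6R)-dienoic acid. The diosphenol (C7 enol, C8 ketone) comes from the ring A/B trienone by C7 hydroxylation and oxidation.
2. Feature used (eremophilane numbering): the C1=C2 alkene of ring A lies between the C3 carbinol carbon and the C9=C10 enone alkene of ring B. Ring A is therefore opened at C1=C2 to a C10 vinyl and a C2 vinyl group on a ring B enone that already carries the cis C3/C4/C5 triad.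
3. That dienone comes from a ring B cyclohexene: C10 vinyl by conjugate addition and dehydrosilylation, C8 ketone by allylic oxidation, C3 carbinol by Felkin–Anh reduction of a vinyl ketone made by Stille acylation.
4. The C4–C5 bond and both of its stereocentres come from an Ireland–Claisen rearrangement of (R)-3-methylcyclohex-2-enyl propanoate, made by CBS reduction of 3-methylcyclohex-2-en-1-one.
5. Ring order: ring B is present from the start and ring A is closed last by metathesis. The side-chain acid is made separately by auxiliary-controlled hydroxymethylation and vinylogous Horner–Wadsworth–Emmons olefination.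

Key step: step 9

Remark: eremophilane numbering is used throughout: ring A is C1, C2, C3, C4, C5, C10; ring B is C5 to C10; C3 bears the ester oxygen, C4 and C5 the methyl groups, C7 the enol hydroxyl, C8 the ketone.
Remark: metal enolates, alkoxides and other ionised forms of a numbered compound are treated as forms of that compound; covalent intermediates that are not isolated carry their own numbers.
Remark: the transient stereocentres at C10 (silyl enol ether of step 8) and at C7 (acyloin of step 10) are left unassigned, because the following operation removes them.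
Remark: the C3 carbinol is made by hydride addition to a vinyl ketone and not by vinyl addition to a C3 aldehyde, because Felkin–Anh addition to the aldehyde would place the C3 oxygen trans to the C4 methyl in ring A.

**Route**

Step 1
Reactants: 1 3-methylcyclohex-2-en-1-one
Product: 2 (R)-3-methylcyclohex-2-en-1-ol
Conditions: (S)-2-methyl-CBS-oxazaborolidine (10 mol %), catecholborane, toluene, -78 °C; then H2O
Reagents that add atoms: none
Why: Corey–Bakshi–Shibata reduction; the oxazaborolidine–borane complex binds the enone with its alkene side as the larger group and delivers hydride to one carbonyl face, which should set the (R)-carbinol.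

Step 2
Reactants: 2 (R)-3-methylcyclohex-2-en-1-ol; 3 propanoyl chloride
Product: 4 (R)-3-methylcyclohex-2-en-1-yl propanoate
Conditions: pyridine, DMAP (cat.), CH2Cl2, 0 °C to rt
Reagents that add atoms: none
Why: O-acylation by nucleophilic acyl substitution under mild base; the carbinol centre is not touched.

Step 3
Reactants: 4 (R)-3-methylcyclohex-2-en-1-yl propanoate
Product: 7 (R)-2-[(S)-1-methylcyclohex-2-en-1-yl]propanoic acid, via silyl ketene acetal 5 (not isolated), via trimethylsilyl ester 6 (not isolated)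
Conditions: LiN(iPr)2, THF–DMPU, -78 °C; Me3SiCl; -78 to 60 °C; then dilute aq. HCl
Reagents that add atoms: none
Why: Ireland–Claisen rearrangement; the [3,3] shift is suprafacial, so the C4–C5 bond forms on the ring face that carried the ester oxygen and fixes quaternary C5, while the (Z)-silyl ketene acetal (C-methyl cis to OSiMe3) reacting through the boat-like transition state usual for cyclohexenyl esters should place the C4 methyl as required (the (E)-acetal through the chair leads to the same C4 epimer).

Step 4
Reactants: 7 (R)-2-[(S)-1-methylcyclohex-2-en-1-yl]propanoic acid; 8 tributyl(vinyl)stannane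
Product: 10 (R)-4-[(S)-1-methylcyclohex-2-en-1-yl]pent-1-en-3-one, via acid chloride 9 (not isolated)
Conditions: (COCl)2, DMF (cat.), CH2Cl2, 0 °C to rt, evaporate; then 8, Pd(PPh3)4 (3 mol %), THF, 50 °C
Reagents that add atoms: none
Why: acid chloride formation followed by Stille acyl coupling (ketone synthesis); zerovalent palladium inserts into the C–Cl bond and the acylpalladium chloride takes the vinyl group from tin, with no base present that could epimerise C4.

Step 5
Reactants: 10 (R)-4-[(S)-1-methylcyclohex-2-en-1-yl]pent-1-en-3-one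
Product: 11 (3S,4R)-4-[(S)-1-methylcyclohex-2-en-1-yl]pent-1-en-3-ol
Conditions: NaBH4, CeCl3·7H2O, MeOH, -78 °C
Reagents that add atoms: none
Why: Luche 1,2-reduction of the enone; under Felkin–Anh control the quaternary C5 substituent stands anti to the incoming hydride and the C4 hydrogen flanks the vinyl group, which should give the (3S) carbinol whose C–O bond ends cis to the C4 methyl in ring A.

Step 6
Reactants: 11 (3S,4R)-4-[(S)-1-methylcyclohex-2-en-1-yl]pent-1-en-3-ol
Product: 12 tert-butyldimethylsilyl ether of 11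
Conditions: TBSOTf, 2,6-lutidine, CH2Cl2, -78 to 0 °C
Reagents that add atoms: tert-butyldimethylsilyl trifluoromethanesulfonate (TBSOTf), CC(C)(C)[Si](C)(C)OS(=O)(=O)C(F)(F)F
Why: O-silylation of the hindered secondary alcohol with the silyl triflate; no stereocentre is affected.

Step 7
Reactants: 12 tert-butyldimethylsilyl ether of 11
Product: 13 (S)-4-[(2R,3S)-3-(tert-butyldimethylsilyloxy)pent-4-en-2-yl]-4-methylcyclohex-2-en-1-one
Conditions: CrO3, 3,5-dimethylpyrazole, CH2Cl2, -20 °C
Reagents that add atoms: chromium trioxide, O=[Cr](=O)=O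
Why: allylic C–H oxidation with the CrO3–3,5-dimethylpyrazole complex; C8 is the only allylic methylene of the ring alkene because C5 is quaternary, and the side-chain C3–H is shielded by the silyl ether and the branched neighbouring carbons.

Step 8
Reactants: 13 (S)-4-[(2R,3S)-3-(tert-butyldimethylsilyloxy)pent-4-en-2-yl]-4-methylcyclohex-2-en-1-one; 14 vinylmagnesium bromide
Product: 16 (R)-4-[(2R,3S)-3-(tert-butyldimethylsilyloxy)pent-4-en-2-yl]-4-methyl-3-vinylcyclohex-2-en-1-one, via trimethylsilyl enol ether 15 (not isolated)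
Conditions: 14, CuBr·SMe2 (10 mol %), Me3SiCl, THF, -78 to -40 °C; then Pd(OAc)2 (1.1 equiv), MeCN, rt
Reagents that add atoms: none
Why: copper-catalysed conjugate addition of the vinyl Grignard reagent with in situ silylation, then Saegusa–Ito dehydrosilylation in which divalent palladium forms the C9 palladium enolate and β-hydride elimination of the C10 hydrogen restores C9=C10, which erases the transient C10 centre.

Step 9
Reactants: 16 (R)-4-[(2R,3S)-3-(tert-butyldimethylsilyloxy)pent-4-en-2-yl]-4-methyl-3-vinylcyclohex-2-en-1-one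
Product: 17 (4aR,5R,6S)-6-(tert-butyldimethylsilyloxy)-4a,5-dimethyl-4,4a,5,6-tetrahydronaphthalen-2(3H)-one
Conditions: RuCl2(=CHPh)(PCy3)(H2IMes) (second-generation Grubbs catalyst, 5 mol %), CH2Cl2 (5 mM), 40 °C, argon sparge
Reagents that add atoms: none
Why: Ring-closing olefin metathesis: the ruthenium alkylidene should load on one of the two monosubstituted alkenes (the C2 vinyl group of the allylic silyl ether or the terminal C1 carbon of the dienone), add to the other through a ruthenacyclobutane and cyclorevert with loss of ethylene to form C1=C2. The closest known reaction type is diene–ene ring-closing metathesis between the terminal alkene of a 1,3-diene and an allylic ether alkene, which gives a cyclohexa-1,3-diene. Ring A closes as a six-membered carbocycle over C2, C3, C4, C5, C10 and C1, the two reacting carbons being joined by a four-atom tether, and the new diene ends conjugated with C8=O. No stereocentre is formed or touched, so the C3/C4/C5 triad built in the open chain passes unchanged into ring A. The step needs site selectivity for the terminal C1 alkene over the internal C9=C10 alkene and cyclisation over intermolecular metathesis; the C9=C10 alkene is trisubstituted and carbonyl-conjugated and therefore unreactive, a closure onto it would have to break ring B, and high dilution with removal of ethylene favours the six-membered ring.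

Step 10
Reactants: 17 (4aR,5R,6S)-6-(tert-butyldimethylsilyloxy)-4a,5-dimethyl-4,4a,5,6-tetrahydronaphthalen-2(3H)-one
Product: 18 (4aR,5R,6S)-6-(tert-butyldimethylsilyloxy)-3-hydroxy-4a,5-dimethyl-4,4a,5,6-tetrahydronaphthalen-2(3H)-one (C7 epimers)
Conditions: NaN(SiMe3)2, THF, -78 °C; then 2-(phenylsulfonyl)-3-phenyloxaziridine, -78 °C
Reagents that add atoms: 2-(phenylsulfonyl)-3-phenyloxaziridine, O=S(=O)(c1ccccc1)N1OC1c1ccccc1
Why: kinetic α′-deprotonation at C7 of the cross-conjugated ketone and enolate hydroxylation with the N-sulfonyloxaziridine (Davis oxidation); the C7 configuration does not matter because the next step removes it.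

Step 11
Reactants: 18 (4aR,5R,6S)-6-(tert-butyldimethylsilyloxy)-3-hydroxy-4a,5-dimethyl-4,4a,5,6-tetrahydronaphthalen-2(3H)-one
Product: 20 (4aS,5R,6S)-6-(tert-butyldimethylsilyloxy)-3-hydroxy-4a,5-dimethyl-5,6-dihydronaphthalen-2(4aH)-one, via 7,8-diketone 19 (not isolated)
Conditions: Dess–Martin periodinane, CH2Cl2, 0 °C to rt
Reagents that add atoms: none
Why: Dess–Martin oxidation of the acyloin to the 7,8-dione, which can enolise only towards C6 and should therefore settle as the diosphenol.

Step 12
Reactants: 20 (4aS,5R,6S)-6-(tert-butyldimethylsilyloxy)-3-hydroxy-4a,5-dimethyl-5,6-dihydronaphthalen-2(4aH)-one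
Product: 21 (4aS,5R,6S)-3,6-dihydroxy-4a,5-dimethyl-5,6-dihydronaphthalen-2(4aH)-one
Conditions: HF·pyridine, THF, 0 °C to rt
Reagents that add atoms: none
Why: fluoride-mediated cleavage of the secondary silyl ether under buffered conditions that the diosphenol and the trienone should tolerate.

Step 13
Reactants: 21 (4aS,5R,6S)-3,6-dihydroxy-4a,5-dimethyl-5,6-dihydronaphthalen-2(4aH)-one
Product: 22 (4aS,5R,6S)-3-(tert-butyldimethylsilyloxy)-6-hydroxy-4a,5-dimethyl-5,6-dihydronaphthalen-2(4aH)-one
Conditions: TBSCl (1.05 equiv), Et3N, CH2Cl2, -20 °C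
Reagents that add atoms: tert-butyldimethylsilyl chloride (TBSCl), CC(C)(C)[Si](C)(C)Cl
Why: chemoselective O-silylation; the acidic enol hydroxyl reacts as its ammonium enolate much faster than the hindered secondary C3 alcohol.

Step 14
Reactants: 23 (R)-4-benzyloxazolidin-2-one; 24 butanoyl chloride
Product: 25 (R)-4-benzyl-3-butanoyloxazolidin-2-one
Conditions: n-BuLi, THF, -78 °C; then 24
Reagents that add atoms: none
Why: N-acylation of the lithiated oxazolidinone by nucleophilic acyl substitution.

Step 15
Reactants: 25 (R)-4-benzyl-3-butanoyloxazolidin-2-one; 26 1,3,5-trioxane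
Product: 27 (R)-4-benzyl-3-[(S)-2-(hydroxymethyl)butanoyl]oxazolidin-2-one
Conditions: TiCl4, iPr2NEt, CH2Cl2, 0 °C; then 26, TiCl4, 0 °C
Reagents that add atoms: none
Why: auxiliary-controlled hydroxymethylation (aldol-type) of the chelated (Z)-titanium enolate with formaldehyde released from trioxane; the electrophile approaches the face opposite the benzyl group, which should set the (S) centre.

Step 16
Reactants: 27 (R)-4-benzyl-3-[(S)-2-(hydroxymethyl)butanoyl]oxazolidin-2-one
Product: 28 (R)-4-benzyl-3-[(S)-2-(tert-butyldimethylsilyloxymethyl)butanoyl]oxazolidin-2-one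
Conditions: TBSCl, imidazole, DMF, rt
Reagents that add atoms: tert-butyldimethylsilyl chloride (TBSCl), CC(C)(C)[Si](C)(C)Cl
Why: O-silylation of the primary alcohol; the α-stereocentre is not involved.

Step 17
Reactants: 28 (R)-4-benzyl-3-[(S)-2-(tert-butyldimethylsilyloxymethyl)butanoyl]oxazolidin-2-one
Product: 29 (R)-2-(tert-butyldimethylsilyloxymethyl)butan-1-ol
Conditions: LiBH4, Et2O, MeOH (1 equiv), 0 °C
Reagents that add atoms: none
Why: reductive cleavage of the imide with LiBH4 gives the primary alcohol and returns the auxiliary without touching the α-stereocentre.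

Step 18
Reactants: 29 (R)-2-(tert-butyldimethylsilyloxymethyl)butan-1-ol
Product: 30 (S)-2-(tert-butyldimethylsilyloxymethyl)butanal
Conditions: Dess–Martin periodinane, CH2Cl2, 0 °C
Reagents that add atoms: none
Why: Dess–Martin oxidation under non-basic conditions, chosen to limit epimerisation of the α-branched aldehyde, which is used at once.

Step 19
Reactants: 30 (S)-2-(tert-butyldimethylsilyloxymethyl)butanal; 31 triethyl 4-phosphonocrotonate
Product: 32 ethyl (2E,4E,6R)-6-(tert-butyldimethylsilyloxymethyl)octa-2,4-dienoate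
Conditions: 31, LiN(SiMe3)2, THF, -78 to 0 °C
Reagents that add atoms: none
Why: vinylogous Horner–Wadsworth–Emmons olefination; the stabilised phosphonate anion should give the (2E,4E)-dienoate, and the low temperature protects the α-stereocentre of the aldehyde.

Step 20
Reactants: 32 ethyl (2E,4E,6R)-6-(tert-butyldimethylsilyloxymethyl)octa-2,4-dienoate
Product: 33 (2E,4E,6R)-6-(tert-butyldimethylsilyloxymethyl)octa-2,4-dienoic acid
Conditions: LiOH, THF–MeOH–H2O, rt; then aq. HCl to pH 4
Reagents that add atoms: lithium hydroxide, [Li+].[OH-]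
Why: saponification of the ethyl ester; the primary silyl ether should survive aqueous LiOH and brief mild acidification.

Step 21
Reactants: 22 (4aS,5R,6S)-3-(tert-butyldimethylsilyloxy)-6-hydroxy-4a,5-dimethyl-5,6-dihydronaphthalen-2(4aH)-one; 33 (2E,4E,6R)-6-(tert-butyldimethylsilyloxymethyl)octa-2,4-dienoic acid
Product: 35 bis(tert-butyldimethylsilyl) ether of septeremophilane E, via mixed anhydride 34 (not isolated)
Conditions: 2,4,6-trichlorobenzoyl chloride, Et3N, THF, rt; then 22, DMAP, toluene, rt
Reagents that add atoms: none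
Why: Yamaguchi esterification; DMAP attacks the mixed anhydride at the dienoyl carbonyl and the acylpyridinium acylates the C3 hydroxyl with retention at C3.

Step 22
Reactants: 35 bis(tert-butyldimethylsilyl) ether of septeremophilane E
Product: 36 septeremophilane E
Conditions: HF·pyridine, THF–pyridine, 0 °C to rt
Reagents that add atoms: none
Why: global fluoride desilylation of the enol and primary silyl ethers, conditions under which the dienoate ester and the diosphenol should persist.

**Compound list**

1 | 3-methylcyclohex-2-en-1-one | CC1=CC(=O)CCC1 | starting material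
2 | (R)-3-methylcyclohex-2-en-1-ol | CC1=C[C@H](O)CCC1 | intermediate
3 | propanoyl chloride | CCC(=O)Cl | starting material
4 | (R)-3-methylcyclohex-2-en-1-yl propanoate | CCC(=O)O[C@H]1C=C(C)CCC1 | intermediate
5 | (Z)-silyl ketene acetal of 4, trimethyl{[(Z)-1-{[(R)-3-methylcyclohex-2-en-1-yl]oxy}prop-1-en-1-yl]oxy}silane | C/C=C(/O[C@H]1C=C(C)CCC1)O[Si](C)(C)C | intermediate (not isolated)
6 | trimethylsilyl (R)-2-[(S)-1-methylcyclohex-2-en-1-yl]propanoate | C[Si](C)(C)OC(=O)[C@H](C)[C@@]1(C)CCCC=C1 | intermediate (not isolated)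
7 | (R)-2-[(S)-1-methylcyclohex-2-en-1-yl]propanoic acid | OC(=O)[C@H](C)[C@@]1(C)CCCC=C1 | intermediate
8 | tributyl(vinyl)stannane | C=C[Sn](CCCC)(CCCC)CCCC | starting material
9 | (R)-2-[(S)-1-methylcyclohex-2-en-1-yl]propanoyl chloride | ClC(=O)[C@H](C)[C@@]1(C)CCCC=C1 | intermediate (not isolated)
10 | (R)-4-[(S)-1-methylcyclohex-2-en-1-yl]pent-1-en-3-one | C=CC(=O)[C@H](C)[C@@]1(C)CCCC=C1 | intermediate
11 | (3S,4R)-4-[(S)-1-methylcyclohex-2-en-1-yl]pent-1-en-3-ol | C=C[C@H](O)[C@H](C)[C@@]1(C)CCCC=C1 | intermediate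
12 | tert-butyldimethylsilyl ether of 11 | CC(C)(C)[Si](C)(C)O[C@@H](C=C)[C@H](C)[C@@]1(C)CCCC=C1 | intermediate
13 | (S)-4-[(2R,3S)-3-(tert-butyldimethylsilyloxy)pent-4-en-2-yl]-4-methylcyclohex-2-en-1-one | CC(C)(C)[Si](C)(C)O[C@@H](C=C)[C@H](C)[C@@]1(C)CCC(=O)C=C1 | intermediate
14 | vinylmagnesium bromide | C=C[Mg]Br | starting material
15 | trimethylsilyl enol ether of the 3-vinylcyclohexanone from 13 (C10 epimers, unassigned) | CC(C)(C)[Si](C)(C)O[C@@H](C=C)[C@H](C)[C@@]1(C)CCC(O[Si](C)(C)C)=CC1C=C | intermediate (not isolated)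
16 | (R)-4-[(2R,3S)-3-(tert-butyldimethylsilyloxy)pent-4-en-2-yl]-4-methyl-3-vinylcyclohex-2-en-1-one (metathesis precursor) | CC(C)(C)[Si](C)(C)O[C@@H](C=C)[C@H](C)[C@@]1(C)CCC(=O)C=C1C=C | intermediate
17 | (4aR,5R,6S)-6-(tert-butyldimethylsilyloxy)-4a,5-dimethyl-4,4a,5,6-tetrahydronaphthalen-2(3H)-one (3-O-silyl trinoreremophila-1,9-dien-8-one) | CC(C)(C)[Si](C)(C)O[C@H]1C=CC2=CC(=O)CC[C@]2(C)[C@H]1C | intermediate
18 | 7-hydroxy derivative of 17 (C7 epimers, unassigned) | CC(C)(C)[Si](C)(C)O[C@H]1C=CC2=CC(=O)C(O)C[C@]2(C)[C@H]1C | intermediate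
19 | 7,8-diketone, (4aR,5R,6S)-6-(tert-butyldimethylsilyloxy)-4a,5-dimethyl-4,4a,5,6-tetrahydronaphthalene-2,3-dione | CC(C)(C)[Si](C)(C)O[C@H]1C=CC2=CC(=O)C(=O)C[C@]2(C)[C@H]1C | intermediate (not isolated)
20 | (4aS,5R,6S)-6-(tert-butyldimethylsilyloxy)-3-hydroxy-4a,5-dimethyl-5,6-dihydronaphthalen-2(4aH)-one (3-O-silyl diosphenol) | CC(C)(C)[Si](C)(C)O[C@H]1C=CC2=CC(=O)C(O)=C[C@]2(C)[C@H]1C | intermediate
21 | (4aS,5R,6S)-3,6-dihydroxy-4a,5-dimethyl-5,6-dihydronaphthalen-2(4aH)-one | O[C@H]1C=CC2=CC(=O)C(O)=C[C@]2(C)[C@H]1C | intermediate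
22 | (4aS,5R,6S)-3-(tert-butyldimethylsilyloxy)-6-hydroxy-4a,5-dimethyl-5,6-dihydronaphthalen-2(4aH)-one | O[C@H]1C=CC2=CC(=O)C(O[Si](C)(C)C(C)(C)C)=C[C@]2(C)[C@H]1C | intermediate
23 | (R)-4-benzyloxazolidin-2-one | O=C1N[C@H](Cc2ccccc2)CO1 | starting material
24 | butanoyl chloride | CCCC(=O)Cl | starting material
25 | (R)-4-benzyl-3-butanoyloxazolidin-2-one | CCCC(=O)N1[C@H](Cc2ccccc2)COC1=O | intermediate
26 | 1,3,5-trioxane | C1OCOCO1 | starting material
27 | (R)-4-benzyl-3-[(S)-2-(hydroxymethyl)butanoyl]oxazolidin-2-one | CC[C@@H](CO)C(=O)N1[C@H](Cc2ccccc2)COC1=O | intermediate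
28 | (R)-4-benzyl-3-[(S)-2-(tert-butyldimethylsilyloxymethyl)butanoyl]oxazolidin-2-one | CC[C@@H](CO[Si](C)(C)C(C)(C)C)C(=O)N1[C@H](Cc2ccccc2)COC1=O | intermediate
29 | (R)-2-(tert-butyldimethylsilyloxymethyl)butan-1-ol | CC[C@H](CO)CO[Si](C)(C)C(C)(C)C | intermediate
30 | (S)-2-(tert-butyldimethylsilyloxymethyl)butanal | CC[C@H](C=O)CO[Si](C)(C)C(C)(C)C | intermediate
31 | triethyl 4-phosphonocrotonate, ethyl (E)-4-(diethoxyphosphoryl)but-2-enoate | CCOC(=O)/C=C/CP(=O)(OCC)OCC | starting material
32 | ethyl (2E,4E,6R)-6-(tert-butyldimethylsilyloxymethyl)octa-2,4-dienoate | CC[C@H](/C=C/C=C/C(=O)OCC)CO[Si](C)(C)C(C)(C)C | intermediate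
33 | (2E,4E,6R)-6-(tert-butyldimethylsilyloxymethyl)octa-2,4-dienoic acid | CC[C@H](/C=C/C=C/C(=O)O)CO[Si](C)(C)C(C)(C)C | intermediate
34 | mixed anhydride of 33 with 2,4,6-trichlorobenzoic acid | CC[C@H](/C=C/C=C/C(=O)OC(=O)c1c(Cl)cc(Cl)cc1Cl)CO[Si](C)(C)C(C)(C)C | intermediate (not isolated)
35 | bis(tert-butyldimethylsilyl) ether of septeremophilane E (enol and primary hydroxyl silylated) | CC[C@H](/C=C/C=C/C(=O)O[C@H]1C=CC2=CC(=O)C(O[Si](C)(C)C(C)(C)C)=C[C@]2(C)[C@H]1C)CO[Si](C)(C)C(C)(C)C | intermediate
36 | septeremophilane E, (1R,2S,8aS)-7-hydroxy-1,8a-dimethyl-6-oxo-1,2,6,8a-tetrahydronaphthalen-2-yl (2E,4E,6R)-6-(hydroxymethyl)octa-2,4-dienoate | CC[C@H](/C=C/C=C/C(=O)O[C@H]1C=CC2=CC(=O)C(O)=C[C@]2(C)[C@H]1C)CO | target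

**Step count and risks**

Total step count: 22. Longest linear sequence: 15 steps (steps 1 to 13, 21 and 22, from 3-methylcyclohex-2-en-1-one).

Three steps most likely to fail:

Step 9 (ring-closing metathesis). What may go wrong: the ruthenium alkylidene loads slowly on the C2 alkene, which is flanked by the bulky silyl ether, so the catalyst rests on the diene terminus as a conjugated vinylalkylidene and intermolecular metathesis or catalyst decay overtakes cyclisation. The fallback sets out from 16. The silyl group is removed with HF·pyridine to give the free allylic alcohol (R)-4-[(2R,3S)-3-hydroxypent-4-en-2-yl]-4-methyl-3-vinylcyclohex-2-en-1-one F1. A free allylic hydroxyl generally speeds alkylidene loading on the adjacent alkene, so F1 should close with the same ruthenium catalyst (1,4-benzoquinone added against ruthenium hydride isomerisation) to the hydroxy trienone (4aR,5R,6S)-6-hydroxy-4a,5-dimethyl-4,4a,5,6-tetrahydronaphthalen-2(3H)-one F2. Silylation with TBSOTf and 2,6-lutidine comes back to the route at 17.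

Step 7 (allylic oxidation). What may go wrong: hydrogen abstraction at the side-chain C3–H, which is both allylic and α to oxygen, or attack on the terminal alkene competes with oxidation of the ring methylene. The fallback sets out from 12. The more electron-rich ring alkene is epoxidised selectively with mCPBA to the C9–C10 epoxide of 12 F3. LiNEt2 isomerises it to the allylic alcohol (6R)-6-[(2R,3S)-3-(tert-butyldimethylsilyloxy)pent-4-en-2-yl]-6-methylcyclohex-2-en-1-ol F4 (hydroxyl on C10, alkene at C8=C9, since only C8 carries β-hydrogens). Dess–Martin oxidation gives the enone (R)-6-[(2R,3S)-3-(tert-butyldimethylsilyloxy)pent-4-en-2-yl]-6-methylcyclohex-2-en-1-one F5. Reagent 14 with CeCl3 adds 1,2 to give the tertiary bis-allylic alcohol (6R)-6-[(2R,3S)-3-(tert-butyldimethylsilyloxy)pent-4-en-2-yl]-6-methyl-1-vinylcyclohex-2-en-1-ol F6. Oxidative 1,3-transposition with pyridinium chlorochromate [C5H5NH][CrO3Cl] (Dauben–Babler oxidation) moves the oxygen to C8 and the alkene to C9=C10. The fallback comes back to the route at 16 and makes step 8 unnecessary.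

Step 3 (Ireland–Claisen rearrangement). What may go wrong: incomplete control of ketene acetal geometry together with poor discrimination between boat-like and chair-like transition states, which would deliver both C4 epimers. The fallback sets out from 2. A Johnson–Claisen rearrangement with triethyl orthoacetate (propanoic acid catalyst, 140 °C) creates only the quaternary centre and gives ethyl 2-[(R)-1-methylcyclohex-2-en-1-yl]acetate F7. Saponification gives 2-[(R)-1-methylcyclohex-2-en-1-yl]acetic acid F8. Activation as the pivaloyl mixed anhydride and reaction with lithiated 23 gives (R)-4-benzyl-3-{2-[(R)-1-methylcyclohex-2-en-1-yl]acetyl}oxazolidin-2-one F9. Methylation of its sodium enolate with iodomethane is steered by the auxiliary and should give (R)-4-benzyl-3-{(R)-2-[(S)-1-methylcyclohex-2-en-1-yl]propanoyl}oxazolidin-2-one F10. LiOH–H2O2 then releases the acid, returns 23, and comes back to the route at 7.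

Further compounds
F1 | step 9 | (R)-4-[(2R,3S)-3-hydroxypent-4-en-2-yl]-4-methyl-3-vinylcyclohex-2-en-1-one | O[C@@H](C=C)[C@H](C)[C@@]1(C)CCC(=O)C=C1C=C
F2 | step 9 | (4aR,5R,6S)-6-hydroxy-4a,5-dimethyl-4,4a,5,6-tetrahydronaphthalen-2(3H)-one | O[C@H]1C=CC2=CC(=O)CC[C@]2(C)[C@H]1C
F3 | step 7 | C9–C10 epoxide of 12 (epoxide configuration unassigned) | CC(C)(C)[Si](C)(C)O[C@@H](C=C)[C@H](C)[C@@]1(C)CCCC2OC12
F4 | step 7 | (6R)-6-[(2R,3S)-3-(tert-butyldimethylsilyloxy)pent-4-en-2-yl]-6-methylcyclohex-2-en-1-ol (carbinol epimers) | CC(C)(C)[Si](C)(C)O[C@@H](C=C)[C@H](C)[C@@]1(C)CCC=CC1O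
F5 | step 7 | (R)-6-[(2R,3S)-3-(tert-butyldimethylsilyloxy)pent-4-en-2-yl]-6-methylcyclohex-2-en-1-one | CC(C)(C)[Si](C)(C)O[C@@H](C=C)[C@H](C)[C@@]1(C)CCC=CC1=O
F6 | step 7 | (6R)-6-[(2R,3S)-3-(tert-butyldimethylsilyloxy)pent-4-en-2-yl]-6-methyl-1-vinylcyclohex-2-en-1-ol (carbinol epimers) | CC(C)(C)[Si](C)(C)O[C@@H](C=C)[C@H](C)[C@@]1(C)CCC=CC1(O)C=C
F7 | step 3 | ethyl 2-[(R)-1-methylcyclohex-2-en-1-yl]acetate | CCOC(=O)C[C@@]1(C)CCCC=C1
F8 | step 3 | 2-[(R)-1-methylcyclohex-2-en-1-yl]acetic acid | OC(=O)C[C@@]1(C)CCCC=C1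
F9 | step 3 | (R)-4-benzyl-3-{2-[(R)-1-methylcyclohex-2-en-1-yl]acetyl}oxazolidin-2-one | O=C(C[C@@]1(C)CCCC=C1)N1[C@H](Cc2ccccc2)COC1=O
F10 | step 3 | (R)-4-benzyl-3-{(R)-2-[(S)-1-methylcyclohex-2-en-1-yl]propanoyl}oxazolidin-2-one | O=C([C@H](C)[C@@]1(C)CCCC=C1)N1[C@H](Cc2ccccc2)COC1=O
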